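(Readings and results stem from a simulated flask on assumed constants.)

The constants of this flask must be read from two earlier runs that share a catalyst loading and an impurity charge but differ in starting material.

in all of them: free catalyst 0.74 mol%; impurity 0.34 mM
- ochre: starting material 0.035 M; run made earlier
- blue: starting material 0.053 M; run made earlier
- flask: starting material 0.070 M; time 80 min

- ochre (time / min: intermediate / %, target / %): 6.00: 23.9, 0; 10.0: 36.6, 0.8; 15.0: 49.3, 0; 20.0: 60.2, 0.3; 30.0: 74.2, 0; 40.0: 83.9, 0; 60.0: 93.1, 0.1
- blue (time / min: intermediate / %, target / %): 6.00: 23.1, 0.7; 10.0: 35.1, 2.3; 15.0: 44.7, 4.7; 20.0: 53.9, 6.3; 30.0: 61.8, 12.2; 40.0: 64.3, 19.8; 60.0: 61.2, 32.1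

(scatter of a reading: 0.5 percentage points)

* time, not beyond 80 min, at which the flask holds most intermediate
* the amount of intermediate, in percent of the starting material charged, at that time
* the first time at which intermediate reaches 13 %, in the same percent, in min

- what was read earlier has a scatter of 0.5 percentage points, one standard deviation

Starting material lost by 30.0 min gives a first-order constant of 0.0452 min⁻¹ in the ochre run and 0.0449 min⁻¹ in the blue run, so the first step reads the same in both. In the blue run, target gained from 40.0 min to 60.0 min, divided by mean intermediate, gives a second constant of 0.009801 min⁻¹.

The simplest estimate scales this constant with catalyst charged. The ochre run objects: at 60.0 min it reads 0.1 % of target against 32.1 % in the blue run, yet it holds 66.0 % of the blue catalyst. So the better quantity is the working catalyst, catalyst charged minus impurity charged: 0.178 mM in the flask, 0.0522 mM in the blue run and −0.0810 mM in the ochre run, where its sign has crossed zero.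

Perhaps poisoning is slow, though? Then more catalyst stands free early, and the blue constant, read late and carried back to the start, should undershoot early target. It predicts 1.82 % at 10.0 min against 2.3 % read, a gap of about one scatter of 0.5 percentage points, so this reading does not exclude a short burst. With the whole blue catalyst charge free up to that time, the same reckoning gives 13.7 %, more than the reading, so the blue run shows no poisoning as slow as that. The one-for-one subtraction remains an assumption, and the small blue value magnifies any error in it.

Accepting that, the flask's second constant is 0.03342 min⁻¹, which puts the peak at 25.6 min with 42.4 % of intermediate.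

The forecast gives 24.8 min, 41.5 % and 3.3 min, “assuming 1:1 titration and first-order dependence on excess catalyst”. Its second constant of 0.0355 differs from the one reckoned here, and its peak stands earlier and lower.

The flask gives 24.7 min, 41.8 % and 3.21 min.

    starting material → intermediate (k = 0.0461 min⁻¹)
    free catalyst + intermediate → free catalyst + target (k = 198 L mol⁻¹ min⁻¹)
    free catalyst + impurity → spent catalyst (k = 46700 L mol⁻¹ min⁻¹)

Free catalyst in the flask stands at 34.4 % of its charge at 8.00 min and at 34.4 % at 80.0 min. Working catalyst times the second constant of the scheme gives the flask a pseudo-first-order constant of 0.03524 min⁻¹, and with the first constant a peak time of 24.7 min.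

A neighbouring flask, charged with 2.0 × 10⁻⁴ M of impurity, has 0.318 mM of working catalyst, so its constant is 0.0630 min⁻¹ and its peak is reckoned at 18.5 min with 31.2 % of intermediate. Computed, that neighbouring flask peaks at 31.2 %.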